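## Retrosynthetic overview

1. Numbering used throughout: ring carbons C1 (quaternary, CH3 and homofarnesyl), C2 (CH–CH3), C3, C4, C5 (alkylidene) and C6 (CH carrying Cα–Cβ–Cγ–OH); C7 is the exocyclic alkylidene carbon (CH3, CHO). The plan rests on one feature: C7 and Cγ are the two ends of a former six-membered ring A (C5, C6, Cα, Cβ, Cγ, C7) that was fused along C5–C6 to ring B (C1–C6), so the target is a ring-A-cleaved (C7–Cγ seco) decalin of squalene origin.
2. Functional-group level: the C7 formyl group is traced back to a methyl group of a C5 isopropylidene (oxidative 1,3-transposition of a C5 tertiary isopropenyl carbinol, itself made by a singlet-oxygen ene reaction), and the Cγ alcohol to an aldehyde. This leads to marneral 4.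
3. Key disconnection: 4 is opened to (3S)-2,3-oxidosqualene 3. A marneral-synthase-type oxidosqualene cyclase forms C5–C7 and C1–C6, moves a methyl group to C1 and cleaves C7–Cγ (Grob), setting C1, C2 and C6.
4. 3 goes back to squalene 1 through the terminal bromohydrin 2.
5. Ring order in the forward sense: ring A first (transient), ring B second, ring A reopened in the same operation; ring B is the only ring that reaches the target.

Key step: step 3

Remark: the cyclase is treated as a catalyst (cell-free homogenate of an erg7-deficient Saccharomyces cerevisiae strain expressing the marneral synthase gene MRN1 of Arabidopsis thaliana) and its preparation is not counted as a step; epoxide 3 is carried as the racemate because only its (3S)-enantiomer is expected to be a substrate.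

## Route

Step 1
Reactants: 1 squalene
Product: 2 (3RS)-3-bromo-2,3-dihydrosqualen-2-ol (terminal bromohydrin, racemic at C3)
Conditions: NBS (1.1 equiv), THF/H2O, 0 °C; unreacted 1 recovered
Reagents that add atoms: N-bromosuccinimide, O=C1CCC(=O)N1Br; water, O
Why: Electrophilic bromohydrin formation, in which the coiled polyene in the aqueous medium exposes its terminal trisubstituted alkenes and water opens the bromonium ion at the tertiary carbon (Markovnikov); the C3 centre forms racemic, which is accepted because step 3 selects.

Step 2
Reactants: 2 terminal bromohydrin
Product: 3 (3S)-2,3-oxidosqualene, obtained as the racemate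
Conditions: K2CO3, MeOH, 23 °C
Reagents that add atoms: none
Why: Intramolecular Williamson-type SN2 closure of the bromohydrin alkoxide gives the trisubstituted epoxide without touching the other alkenes.

Step 3
Reactants: 3 (3S)-2,3-oxidosqualene (used as the racemate)
Product: 4 marneral (ring B with C5 isopropylidene and Cγ aldehyde)
Conditions: marneral synthase MRN1 (yeast cell-free homogenate), 0.1 M sodium phosphate pH 6.2, 0.1% Tween 80, 25 °C, 24–48 h, argon; hexane extraction, Et3N-deactivated silica; crude 4 used at once
Reagents that add atoms: none
Why: In the active site the epoxide of (3S)-3 is protonated while the chain is held in a chair–boat fold; the C5=C6 alkene opens the epoxide at C7 (ring A) and the C1=C2 alkene adds to the C6 cation (ring B), which leaves a tertiary cation at C2, after which a hydride moves from C1 to C2, the methyl group from C6 to C1 and a hydride from C5 to C6, and the C5 cation is discharged by Grob fragmentation of the C7–Cγ bond to the Cγ aldehyde and the C5=C7 isopropylidene (atoms of 3 carry the numbers they have in 4). The closest known reaction type is the enzymatic cation–olefin bicyclisation of oxidosqualene with backbone rearrangement and ring A fragmentation, as done by oxidosqualene cyclases of the marneral synthase class; it is known as a biosynthetic reaction but not as a preparative one. Ring A closes 6-endo through a chair and is reopened within the cascade, and ring B, the ring C1–C6 that remains, closes 6-endo through a boat. C1, C2 and C6 are controlled by the enzyme-imposed fold together with the E alkenes and the (3S)-epoxide: the boat closure puts the C1 hydrogen and the C6 methyl group on the same face, and each 1,2-shift is suprafacial, so C2 gains its hydrogen, C1 its methyl group and C6 its hydrogen on fixed faces. The step needs the cascade to stop after two rings and to end by fragmentation instead of proton loss or a third ring closure; this is secured by the active site and not by the substrate, whose (3R)-enantiomer is expected to pass through unchanged.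

Step 4
Reactants: 4 marneral
Product: 5 marnerol (Cγ primary alcohol)
Conditions: NaBH4, EtOH, 0 °C
Reagents that add atoms: none
Why: Chemoselective borohydride reduction of the aldehyde leaves the four isolated alkenes and the three stereocentres untouched and removes the carbonyl group that could re-close onto the C5=C7 alkene (Prins).

Step 5
Reactants: 5 marnerol
Product: 6 marnerol tert-butyldimethylsilyl ether
Conditions: TBSCl, imidazole, DMF, 23 °C
Reagents that add atoms: tert-butyldimethylsilyl chloride, CC(C)(C)[Si](C)(C)Cl
Why: Silyl ether formation masks the primary alcohol against the chromium oxidant of step 7 and against capture of a C5 allyl cation.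

Step 6
Reactants: 6 marnerol silyl ether
Product: 8 C5 tertiary isopropenyl carbinol (mixture of C5 epimers), via C5 hydroperoxide 7 (not isolated)
Conditions: O2, H2TPP (cat.), white LED, CH2Cl2, −20 °C, to partial conversion; then PPh3, 0 °C; unreacted 6 recovered
Reagents that add atoms: dioxygen, O=O
Why: Schenck ene reaction of singlet oxygen, which should take the tetrasubstituted C5=C7 alkene well ahead of the three trisubstituted chain alkenes and, as with isopropylidenecyclohexanes in general, abstract a methyl hydrogen so that oxygen ends on C5, followed by phosphine reduction of the hydroperoxide; the new C5 centre is not controlled and is destroyed in step 7.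

Step 7
Reactants: 8 C5 tertiary isopropenyl carbinol
Product: 9 (2Z)-enal silyl ether (formyl group on C7 on the side of C6), separated from its 2E isomer
Conditions: (C5H5NH)[CrO3Cl] (pyridinium chlorochromate, 3 equiv), Celite, CH2Cl2, 23 °C; chromatography
Reagents that add atoms: pyridinium chlorochromate, [O-][Cr](=O)(=O)Cl.c1cc[nH+]cc1
Why: Babler–Dauben oxidative 1,3-transposition, in which the tertiary allylic chromate ester of 8 rearranges by a [3,3]-sigmatropic shift to the primary allylic chromate that is oxidised to the enal, so both C5 epimers converge; the C5=C7 geometry is fixed in the shift, where C4 and C6 compete for the position beside the C7 methyl group, no strong bias is expected, and the Z isomer 9 is therefore to be separated from the E isomer by chromatography.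

Step 8
Reactants: 9 (2Z)-enal silyl ether
Product: 10 target, (2Z)-2-[(2S,3R,4R)-2-(3-hydroxypropyl)-3,4-dimethyl-3-[(3E,7E)-4,8,12-trimethyltrideca-3,7,11-trien-1-yl]cyclohexylidene]propanal
Conditions: HF·pyridine, pyridine/THF, 0 °C to 23 °C
Reagents that add atoms: none
Why: Fluoride-mediated desilylation under buffered, non-basic conditions frees the Cγ alcohol without forming the dienolate that would endanger the enal geometry and the γ-stereocentre C6.

## Compound list

1 | squalene, (6E,10E,14E,18E)-2,6,10,15,19,23-hexamethyltetracosa-2,6,10,14,18,22-hexaene | CC(C)=CCC/C(C)=C/CC/C(C)=C/CC/C=C(\C)CC/C=C(\C)CCC=C(C)C | starting material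
2 | (3RS)-3-bromo-2,3-dihydrosqualen-2-ol, terminal bromohydrin, racemic at C3, remaining alkenes E | CC(C)=CCC/C(C)=C/CC/C(C)=C/CC/C=C(\C)CC/C=C(\C)CCC(Br)C(C)(C)O | intermediate
3 | (3S)-2,3-oxidosqualene, made and used as the racemate (the 3R antipode is a passenger) | CC(C)=CCC/C(C)=C/CC/C(C)=C/CC/C=C(\C)CC/C=C(\C)CC[C@@H]1OC1(C)C | intermediate
4 | marneral, 3-[(1S,2R,3R)-2,3-dimethyl-6-(propan-2-ylidene)-2-[(3E,7E)-4,8,12-trimethyltrideca-3,7,11-trien-1-yl]cyclohexyl]propanal | CC(C)=CCC/C(C)=C/CC/C(C)=C/CC[C@]1(C)[C@H](C)CCC(=C(C)C)[C@H]1CCC=O | intermediate
5 | marnerol, the Cγ primary alcohol of 4 | CC(C)=CCC/C(C)=C/CC/C(C)=C/CC[C@]1(C)[C@H](C)CCC(=C(C)C)[C@H]1CCCO | intermediate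
6 | marnerol tert-butyldimethylsilyl ether | CC(C)=CCC/C(C)=C/CC/C(C)=C/CC[C@]1(C)[C@H](C)CCC(=C(C)C)[C@H]1CCCO[Si](C)(C)C(C)(C)C | intermediate
7 | C5 hydroperoxide: C5 carries OOH and isopropenyl (C5 epimers); C1, C2, C6 as in 6 | CC(C)=CCC/C(C)=C/CC/C(C)=C/CC[C@]1(C)[C@H](C)CCC(OO)(C(C)=C)[C@H]1CCCO[Si](C)(C)C(C)(C)C | intermediate (not isolated)
8 | C5 tertiary isopropenyl carbinol (C5 epimers); C1, C2, C6 as in 6 | CC(C)=CCC/C(C)=C/CC/C(C)=C/CC[C@]1(C)[C@H](C)CCC(O)(C(C)=C)[C@H]1CCCO[Si](C)(C)C(C)(C)C | intermediate
9 | (2Z)-enal silyl ether, the tert-butyldimethylsilyl ether of the target | CC(C)=CCC/C(C)=C/CC/C(C)=C/CC[C@]1(C)[C@H](C)CC/C(=C(\C)C=O)[C@H]1CCCO[Si](C)(C)C(C)(C)C | intermediate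
10 | (2Z)-2-[(2S,3R,4R)-2-(3-hydroxypropyl)-3,4-dimethyl-3-[(3E,7E)-4,8,12-trimethyltrideca-3,7,11-trien-1-yl]cyclohexylidene]propanal | CC(C)=CCC/C(C)=C/CC/C(C)=C/CC[C@]1(C)[C@H](C)CC/C(=C(\C)C=O)[C@H]1CCCO | target

## Step count and risks

Total step count: 8. Longest linear sequence: 8 steps (1 to 10).

Steps most likely to fail:

1. Step 7. Process: the sigmatropic shift may place the new oxygenated carbon on the side of C4 as readily as on the side of C6, so much of the material may end as the E enal; in addition the acidic chromate may ionise the tertiary allylic ester and lead to elimination. Fallback: from 8, a neutral and reversible 1,3-transposition with catalytic Ph3SiOReO3 in Et2O at low temperature should give the primary allylic alcohols. The Z isomer, (Z)-allylic alcohol F1, is separated, and the E isomer and recovered 8 are resubmitted to the same catalyst, since they interconvert through 8. F1 is then oxidised with activated MnO2 in CH2Cl2, and the route is rejoined at 9.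

2. Step 3. Process: slow turnover of the membrane-bound cyclase on the micellar substrate, combined with loss of aldehyde 4 during the long incubation and work-up (autoxidation, Prins-type re-closure onto the C5=C7 alkene), may leave too little 4 for step 4. Fallback: from 3, the cyclase incubation is run as a two-enzyme cascade with horse-liver alcohol dehydrogenase, catalytic NADH and ethanol as hydride donor, so that the aldehyde is reduced as it forms and never accumulates (no new compound, F0); the route is rejoined at 5.

3. Step 6. Process: the ene reaction may also engage the chain alkenes or abstract the ring hydrogen at C4, which would place the oxygen on C7 instead of C5. Fallback: from 6, epoxidation with a deficiency of mCPBA (NaHCO3, CH2Cl2, −40 °C) should give the spiro-epoxide F2. Opening with diethylaluminium 2,2,6,6-tetramethylpiperidide (from Et2AlCl and LiNC9H18, toluene, 0 °C) removes a methyl proton, and the route is rejoined at 8.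

## Further compounds

F1 | step 7 | (Z)-primary allylic alcohol: C7 carries CH3 and CH2OH, with CH2OH on the side of C6; silyl ether retained | CC(C)=CCC/C(C)=C/CC/C(C)=C/CC[C@]1(C)[C@H](C)CC/C(=C(\C)CO)[C@H]1CCCO[Si](C)(C)C(C)(C)C
F0 | step 3 | none | none
F2 | step 6 | C5–C7 spiro-epoxide of 6 (C5 epimers) | CC(C)=CCC/C(C)=C/CC/C(C)=C/CC[C@]1(C)[C@H](C)CCC2(OC2(C)C)[C@H]1CCCO[Si](C)(C)C(C)(C)C
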